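Start with the clock. X forms from E with L, which sits in a second phase, and X later goes back to E; you want the top of X in the flask, whose L charge lies between those of two earlier runs.

| setting | south-west | east | flask |
|---|---|---|---|
| E | 0.74 M | 0.74 M | 0.74 M |
| L | 0.55 equiv | 2.2 equiv | 1.10 equiv |
| remark | run made earlier | run made earlier |  |
| time |  |  | 15 d |
| volume of the second phase over the first |  |  | 1.0 |

- south-west (time / d: X / %, E / %): 0.833: 2.0, 96.2; 1.67: 4.3, 95.4; 2.50: 5.6, 94.8; 5.00: 5.0, 93.8; 8.00: 3.9, 95.5; 15.0: 1.5, 98.1
- east (time / d: X / %, E / %): 0.833: 10.9, 89.7; 1.67: 16.8, 82.3; 2.50: 17.7, 79.7; 5.00: 17.4, 79.9; 8.00: 13.3, 83.9; 15.0: 6.2, 91.2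

(standard deviation of a reading: 0.5 percentage points)

* time up to 15 d at which X stands highest
* the amount of X, in percent of the E charged, at that time

- in the second phase: L; everything else is in the first
- charges count per volume of the first phase; a concentration in a rate is the amount of a species over the volume of its own phase; every rate counts per litre of the first phase
- the earlier runs were read with a standard deviation of 0.5 percentage points
- the earlier runs hold the two phases in the same ratio of volumes as the flask asked about

When does X stand highest? Raising L by a factor of 4.00 leaves the highest reading at 2.50 d in both runs, and the east run still reads 17.4% at 5.00 d, so I place the top of the flask between those two times as well.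

How high, then? Work on a logarithmic scale, where the flask is the symmetric point, with 2.00 times the south-west charge and half the east one. The peak order n, the slope of the logarithm of the highest reading of X against the logarithm of L at fixed E, an apparent reaction order, reads 0.830 from the readings 5.6% and 17.7%, and it puts the flask at 9.96%.

The forecast says 10.5% at 3.3 d, higher than my figure, and it reads the two runs in its own way: “Peak heights are about 6% and 18.5%, a factor of about 3.1 for 4× L”.

The flask gives 10.7% at 3.42 d, inside my window and 0.74 percentage points above my figure.

    Q ⇌ L, rate k1*([Q] - [L]/K1) per volume of the first phase (partition coefficient = 1.53, kL = 0.186 /h)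
    E + Q ⇌ X (K = 2.50 /M, k = 0.0154 /M/h)
    Q + X → D (k = 0.00910 /M/h)
    Q → J (k = 0.0550 /h)

In the flask, Q, the reagent in the reaction phase, has a half-life of 0.53 d by the step to J, another product, shorter than the 2.5 d by the forward step to X with the other concentrations as charged, and by 3.00 d the flask has 71% of its turnover to J up to 15 d behind it. A neighbour flask with 1.9 M of E and the flask's equivalents is charged with 2.09 M of L per litre of the first phase against 1.63 M in the east run; n was read at fixed E, so counting it on that concentration is an assumption, which lifts the east reading to 21.8%, and that neighbour tops out at 20.5%.

(Readings and results are simulated for substances that don't exist.)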